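The data are calculated for substances that don't exist, noise included.

Whatever leaves G must stand afterwards in Q, E, X or J, so the bottom of the asked share is one quantity, the charge of G that has gone anywhere, and I reckon that from the rate and divide the Q into it.

| flask | G | Z | L | remark | time |
|---|---|---|---|---|---|
| Monday's | 0.21 M | 0.384 M | 0.16 M (fed, over 0.20 min) | run made earlier |  |
| Thursday's | 0.48 M | 0.384 M | 0.16 M (fed, over 0.20 min) | run made earlier |  |
| Tuesday's | 0.32 M | 0.58 M | 0.16 M (fed, over 0.20 min) | run made earlier |  |
| gamma | 0.32 M | 0.384 M | 0.160 M (fed, over 0.20 min) |  | 30 min |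
| alpha | 0.32 M | 0.384 M | 0.160 M (fed, over 0.60 min) |  | 30 min |
| delta | 0.32 M | 0.384 M | 0.160 M (fed, over 2.0 min) |  | 30 min |
| eta | 0.32 M | 0.384 M | 0.160 M (fed, over 6.0 min) |  | 30 min |

- Monday's (time / min: Q / %, E / %, X / %): 5.00: 5.9, 2.2, 0.4; 10.0: 8.2, 3.7, 1.3; 15.0: 8.8, 4.0, 2.0; 20.0: 8.4, 3.3, 3.2; 25.0: 7.1, 3.4, 2.8; 30.0: 7.7, 1.8, 3.7
- Thursday's (time / min: Q / %, E / %, X / %): 5.00: 5.7, 1.3, 1.3; 10.0: 7.6, 1.4, 3.6; 15.0: 7.3, 1.8, 4.3; 20.0: 6.9, 2.5, 5.6; 25.0: 5.9, 1.1, 6.4; 30.0: 4.6, 0.7, 7.7
- Tuesday's (time / min: Q / %, E / %, X / %): 6.00: 8.8, 4.6, 1.2; 12.0: 9.9, 6.3, 3.4; 20.0: 9.1, 4.2, 4.8; 25.0: 9.3, 3.0, 6.2; 30.0: 7.5, 3.5, 7.3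

(readings scatter by 0.5 percentage points)

- percentages count the G that a species holds: one X counts as two
- the numbers in the tables scatter by 0.5 percentage points (one standard deviation)
- "hardly changes" means that all values lie within two and a half points (for a concentration: within two and a half percent of the largest)

* share of Q in all that became Q or E or X or J for gamma, alpha, delta, eta, in this order
* how that number moves from the first to the last of them (rises, then falls / rises all the way / falls all the way / hardly changes / falls, then rises)

In the first minutes, Monday's visible Q, E and X together gain 0.0170 min⁻¹ as a fraction of the charge, and Thursday's gain 0.0166 min⁻¹ with twice the G, so within the scatter of these readings this fractional rate does not follow G's concentration, while Tuesday's, with more Z, reads 0.0243 min⁻¹. Unslowed, that rate would move 0.510 of the charge in 30 min. But it shrinks with the G and the Z left, and integrating both brakes, with one Z lost per G, gives the passage, the fraction of the G charged that has left G by the asked time, as 0.347. At the end of this reckoning, my G brake stands at 0.653 and my Z brake at 0.711, so my estimated rate has fallen to 0.464 of its start. I leave out L taking Q back, as I left unseen J out of the starting rate, and these two err in opposite directions. Monday's and Thursday's last Q readings average 0.0615, so my share is 0.177. The longest feed lasts 6.0 min, much less than the 30 min of the run, and by my starting rate about 0.102 of the charge passes in it, so I expect a flat row.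

The forecast gives 41%, 41%, 40.5%, 39.5%, shape hardly changes, and says “J is the main uncertainty”; its level is higher than my share, its shape agrees with mine.

The flask gives 15.3%, 15.3%, 15.2%, 15.2%, shape hardly changes.

    G + Z ⇌ L + Q (K = 0.260, k = 0.0700 M⁻¹ min⁻¹)
    Q + Z ⇌ L + E (K = 0.270, k = 0.350 M⁻¹ min⁻¹)
    G + Q → X (k = 0.0590 M⁻¹ min⁻¹)
    Q → J (k = 0.130 min⁻¹)

In gamma, 61% of G is left at 30.0 min, so the passage is 39.0% against my 34.7%, and Q's 6.00% over it returns 15.4%; delta, with its feed ten times as long, keeps 60.7% of G, a passage of 39.3%. In gamma, Q's half-life by turning into J alone, 5.3 min, is shorter than its 37 min by G + Q into X alone with G as charged, and at 30.0 min gamma holds J at 26.0% against X at 5.65%.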